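**Assumptions:** The target is achiral with no stereocentres, so "single enantiomer" reduces to the single (Z) geometry of the exocyclic C5=CH bond (aryl cis to the ring O, as the SMILES shows). 4-Bromofuran-2(5H)-one is treated as a catalogue item. If it is unavailable, it is one step from tetronic acid with (COBr)2/DMF.

## Retrosynthetic overview
1. Disconnect the exocyclic (Z)-C5=CH bond by a vinylogous Knoevenagel/aldol condensation, giving 4-(4-hydroxyphenyl)furan-2(5H)-one and 3-bromo-4-methoxybenzaldehyde.
2. Disconnect the C4–aryl bond by Suzuki–Miyaura coupling, giving 4-bromofuran-2(5H)-one and 4-hydroxyphenylboronic acid.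
3. No ring is formed in the route. The butenolide and both arenes are purchased intact, and the Br and OMe arrive already placed in the aldehyde.
4. The ArBr-containing fragment is added last, after the Pd step, so there is no competing oxidative addition. The route uses no protecting groups.

## Route

**Step 1**
Reactants: **1**, 4-bromofuran-2(5H)-one (1.0 equiv); **2**, 4-hydroxyphenylboronic acid (1.2 equiv)
Product: **3**, 4-(4-hydroxyphenyl)furan-2(5H)-one
Conditions: PdCl2(PPh3)2 (5 mol %), 2 M aq KF (3 equiv), THF, degassed, 60 °C, 6–12 h; acidify to pH 4–5, extract with EtOAc
Reagents that add atoms: none beyond the listed reactants. The 4-hydroxyphenyl group comes from **2**, OB(O)c1ccc(O)cc1.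
Why: This is a Suzuki–Miyaura coupling in which the β-bromo-enoate C–Br undergoes fast oxidative addition. The mild fluoride base activates boron without opening the lactone or generating much phenoxide, which could otherwise displace Br by addition–elimination. No stereo-element is created.

**Step 2**
Reactants: **3**, 4-(4-hydroxyphenyl)furan-2(5H)-one (1.0 equiv); **4**, 3-bromo-4-methoxybenzaldehyde (1.1 equiv)
Product: **5**, (Z)-5-(3-bromo-4-methoxybenzylidene)-4-(4-hydroxyphenyl)furan-2(5H)-one
Conditions: piperidine (1.0 equiv), MeOH (0.2 M), rt, 24–48 h, protected from light; 1 M HCl quench, then filter or chromatograph the yellow solid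
Reagents that add atoms: none beyond the listed reactants. The ArCH= unit comes from **4**, COc1ccc(C=O)cc1Br. The aldehyde O leaves as H2O, and piperidine is not incorporated.
Why: This is a vinylogous Knoevenagel condensation. Piperidine forms the iminium ion of **4** and deprotonates the γ-CH2 of **3** to the 2-oxyfuran dienolate, which attacks at C5 and is followed by E1cB elimination. The step is reversible and thermodynamically controlled, so only the Z alkene forms, because the E isomer would force the benzylidene aryl against the C4 aryl. ArBr, OMe, the free phenol and the lactone all tolerate these conditions.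

## Compound list
| No. | Name | SMILES | Role |
|---|---|---|---|
| 1 | 4-bromofuran-2(5H)-one | O=C1C=C(Br)CO1 | starting material |
| 2 | 4-hydroxyphenylboronic acid | OB(O)c1ccc(O)cc1 | starting material |
| 3 | 4-(4-hydroxyphenyl)furan-2(5H)-one | O=C1C=C(c2ccc(O)cc2)CO1 | intermediate |
| 4 | 3-bromo-4-methoxybenzaldehyde | COc1ccc(C=O)cc1Br | starting material |
| 5 | (Z)-5-(3-bromo-4-methoxybenzylidene)-4-(4-hydroxyphenyl)furan-2(5H)-one | COc1ccc(/C=C2\OC(=O)C=C2c2ccc(O)cc2)cc1Br | target |

**Total step count:** 2
**Longest linear sequence:** 2

## Most likely failure points
The route has only two steps, so the third entry is a separate failure mode of Step 2.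

1. **Step 2, low conversion.** Piperidine partly deprotonates the free phenol, and the resulting phenoxide pushes electron density into the butenolide and lowers the γ-CH acidity.
   - Fallback: switch from amine catalysis to a silyl-mediated vinylogous Mukaiyama aldol.
   - Treat **3** and **4** with TBSOTf (3.5 equiv) and iPr2NEt in CH2Cl2. This silylates the phenol in situ, forms the 2-silyloxyfuran and gives the aldol adduct.
   - Add DBU to eliminate TBSO⁻ and form the Z-ylidene, then TBAF/AcOH to free the phenol.

2. **Step 1, side reactions.** The phenoxide may O-arylate **1** to give a 4-aryloxyfuranone, or **1** may hydrolyse or **2** protodeboronate.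
   - Fallback: drop the cross-coupling and build the butenolide around the arene.
   - Esterify 2-bromo-4'-hydroxyacetophenone with diethylphosphonoacetic acid (carboxylate displacement of bromide).
   - Close the ring by intramolecular Horner–Wadsworth–Emmons reaction (DBU/LiCl) to give **3** directly.

3. **Step 2, geometry or integrity of the ylidene.** E/Z mixtures could arise from photoisomerisation, or piperidine could open the γ-ylidene lactone.
   - Fallback: set the Z geometry mechanistically rather than thermodynamically.
   - Couple 2-bromo-4-ethynyl-1-methoxybenzene (the terminal alkyne made from **4**) with (Z)-3-iodo-3-(4-hydroxyphenyl)acrylic acid under Sonogashira conditions. The vinyl iodide reacts in preference to the ArBr.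
   - Cyclise by Ag(I)- or Pd-promoted 5-exo-dig anti-oxymetalation lactonisation, which gives the (Z)-γ-arylidene butenolide stereospecifically.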